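**Remark on the chemistry:** the target has no stereocentre; the two stereocentres formed in the cycloaddition are racemic (one enantiomer is written in the SMILES) and disappear in step 3, dimethyldioxirane (DMDO) is taken as a pre-formed acetone solution, and enecarbamate 4 is purchased.

## Analysis of the target

Compound 15 is a fully aromatic indole, a benzene ring (C3a, C4, C5, C6, C7, C7a) fused through the C3a–C7a bond to a pyrrole ring (N1, C2, C3, C3a, C7a). N1 bears a methyl group, C2 a bromine, C3 a formyl group and C5 and C6 one bromine each, so that of the ring carbons only C4 and C7 carry hydrogen. The molecule is planar and achiral; the only stereocentres met on the way are C3a and C7a of a transient cis-fused tetrahydroindole, and they are erased on aromatisation. The sensitive features are the three C–Br bonds, which exclude alkyllithium reagents, zerovalent palladium, dissolving metals and hydrogenolysis once they are present, and the 2-bromo-3-formyl pair, a vinylogous acyl bromide that is open to addition–elimination by nucleophiles. The difficulty is regiochemical: electrophilic bromination of an indole does not by itself single out C5 and C6, and C2 is a poor site for an electrophile once C3 carries the formyl group. The route therefore builds the benzene ring with both bromines already attached. This rests on the fact that C4(H)–C5(Br)–C6(Br)–C7(H) corresponds atom for atom to the four ring carbons of dioxide 3, whose mirror plane makes C5 and C6 equivalent, while the C3a–C7a bond, with N1 on C7a, is the double bond of enecarbamate 4.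

## Retrosynthetic reasoning

**C2–Br (15 to 13).** The last bond cut is C2–Br. C2–H of 13 lies between N1 and the formyl-bearing C3 and is the most acidic C–H in the molecule, so it can be removed by a hindered zinc amide and the C2–zinc species 14 quenched with an electrophilic bromine source. An electrophilic substitution is not relied on, because C2 is the β-carbon of a vinylogous formamide. The forward step has to metalate C2 in preference to C4 and C7 and must not touch the aryl bromines or the aldehyde.

**C3–CHO (13 to 11).** The formyl carbon is disconnected at C3, the innately nucleophilic position of an N-alkylindole. Forward, a chloroiminium electrophile gives iminium salt 12, which is hydrolysed. Doing this before C2 bromination provides the acidifying group that the last step needs.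

**N1–CH3 (11 to 9).** The methyl group is cut back to the N–H indole 9, alkylated through its sodium salt 10. The methyl group cannot be carried from the start, because an N-alkyl enamine in place of 4 would be unstable and the amine on C7a of the resulting diene would be expelled with ring opening; an acyl group is needed on nitrogen at that stage.

**C2=C3 unsaturation (9 to 8).** The pyrrole double bond is traced back to indoline 8. The dehydrogenation is placed on the free amine because the nitrogen lone pair has to assist hydride loss from C2; the N-acyl indoline 7 would react far more slowly.

**N-protecting group (8 to 7).** The tert-butyl carbamate serves only the cycloaddition and the first aromatisation. It is removed by acid once the six-membered ring is aromatic; before that, acid would ionise the allylic C7a–N bond.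

**Aromatic sextet (7 to 6).** Two hydrogens (on C3a and C7a) are put back, giving the cis-fused cyclohexa-1,3-diene 6. The forward step is an oxidation-level adjustment with a quinone and costs no skeletal bond.

**C3a–C4 and C7–C7a (6 to 3 and 4, through 5).** These two bonds are cut together. This disconnection is chosen because it removes the whole carbocycle in one operation and leaves a four-carbon fragment that already carries both bromines on its inner carbons and is symmetric, so no regiochemical question arises. The other fragment is the intact five-membered nitrogen ring. Forward, a cycloaddition gives bridged adduct 5, which must expel its sulfonyl bridge to give 6.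

**Sulfur oxidation (3 to 1, through 2).** Diene 3 is the S,S-dioxide of the commercial thiophene 1. One oxidation, passing through S-oxide 2, turns an aromatic heterocycle into an electron-poor cyclic diene.

## Alternatives that were turned down

Alternative 1: cobalt-mediated [2+2+2] cocyclisation of an ynamide diyne.
- Disconnection: C3a–C7a, C4–C5 and C6–C7 are cut, so that both rings come from the diyne N-(but-3-yn-1-yl)-N-ethynyl-4-methylbenzenesulfonamide A1 and the symmetric alkyne bis(trimethylsilyl)acetylene A2.
- Forward key step: the cobalt complex CpCo(CO)2 A3 cocyclises A1 with A2 to give 1-tosyl-5,6-bis(trimethylsilyl)indoline A4.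
- For: three C–C bonds and two rings form at once, the symmetry of A2 removes regiochemistry, and A4 is aromatic straight away. On that last point this alternative is stronger than the chosen route, which passes through a labile diene and needs an oxidation.
- Against: C5 and C6 of A4 bear silicon, so two ipso-bromodesilylations are needed. The second acts on a ring already deactivated by the first bromine and competes with protodesilylation. The terminal N-ethynyl sulfonamide A1 is sensitive and takes several steps to prepare, and the cocyclisation with A3 has to outrun its self-oligomerisation. The sulfonyl group must later be removed under reductive or strongly basic conditions that sit badly with two aryl bromides.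
- Comparison: after A4 the same indoline oxidation, N-methylation, C3 formylation and C2 bromination remain, so the sequence is several steps longer. The chosen strategy places both bromines in the ring-forming event and uses two simple components.

Alternative 2: copper-catalysed closure of a dibromovinyl aniline.
- Disconnection: N1–C2 is cut, which leads back to 4,5-dibromo-2-(2,2-dibromovinyl)-N-methylaniline A5.
- Forward key step: CuI A6 with a diamine ligand and an inorganic base couples the N-methylamino group of A5 with the cis vinylic C–Br. This gives 2,5,6-tribromo-1-methyl-1H-indole A7, in which the second vinylic bromine stays as C2–Br.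
- For: in A7 the C2 bromine and the N-methyl group are both in place when the ring closes, and a single Vilsmeier–Haack formylation of A7 then leads to 15. On the C2 halogen this is stronger than the chosen route, and the step count from the arene is lower.
- Against: the 5,6-dibromo problem is moved to the synthesis of the tetrasubstituted benzene A5. Electrophilic bromination of an ortho-aminobenzaldehyde places bromine para to nitrogen (the future C5, correct) and then ortho to nitrogen (the future C7, wrong); the position meta to nitrogen that must become C6 is not reached. The arene would therefore have to come from a nitration with isomer separation, followed by dibromo-olefination, nitro reduction in the presence of four C–Br bonds and mono-N-methylation of a primary aniline. The coupling with A6 must select a vinylic C–Br over two aryl C–Br bonds and avoid intermolecular N-arylation. In the final formylation, chloride may exchange the activated C2 bromine of A7 at the iminium stage.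
- Comparison: the chosen strategy obtains the 5,6-pattern from the symmetry of 3, with no arene-substitution regiochemistry and no metal-catalysed coupling next to several C–Br bonds. It pays for this with a late C2 bromination.

Alternative 3: dibromobenzyne annulation with a dehydroalanine carbamate.
- Disconnection: N1–C7a and C3–C3a are cut.
- Forward key step: a fluoride source converts 4,5-dibromo-2-(trimethylsilyl)phenyl trifluoromethanesulfonate A8 into 4,5-dibromobenzyne A9. The carbamate nitrogen of methyl 2-[(tert-butoxycarbonyl)amino]acrylate A10 adds to A9, and the aryl anion closes onto the terminal alkene carbon to give racemic 1-tert-butyl 2-methyl 5,6-dibromoindoline-1,2-dicarboxylate A11.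
- For: the symmetric aryne A9 fixes the dibromo pattern without any regiochemical question, which equals the chosen strategy on this point. The ring of A11 is aromatic from the outset, and its ester marks the carbon that must end as C2–Br.
- Against: A8 is itself a 1,2,4,5-tetrasubstituted arene, and the usual halogen–metal exchange route to an ortho-silyl phenol derivative cannot be run cleanly beside two further aryl bromines. The ring closure after addition of A10 is a 5-endo-trig conjugate addition that competes with simple protonation of the aryl anion. The ester of A11 is the wrong group at C2 and would have to be exchanged for bromine by hydrolysis and decarboxylative halogenation.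
- Comparison: from A11, indoline oxidation, carbamate-to-methyl exchange and C3 formylation are still needed, so the sequence is clearly longer. The chosen strategy starts from two commercial compounds and carries no group that must later be excised.

Key step: step 2

## Route

Step 1
Reactants: 1 3,4-dibromothiophene
Product: 3 3,4-dibromothiophene 1,1-dioxide, via 3,4-dibromothiophene 1-oxide 2 (not isolated)
Conditions: DMDO (2.5 equiv, acetone solution), CH2Cl2, −20 °C to rt; concentrate cold, use at once
Reagents that add atoms: dimethyldioxirane, CC1(C)OO1
Why: S-oxidation of a thiophene by an electrophilic dioxirane; the second oxygen transfer to the non-aromatic S-oxide 2 should be faster than the first, so dioxide 3 is expected as the product. The neutral conditions leave only volatile material to remove from a diene that is prone to self-dimerise.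

Step 2
Reactants: 3 3,4-dibromothiophene 1,1-dioxide; 4 tert-butyl 2,3-dihydro-1H-pyrrole-1-carboxylate
Product: 6 rac-cis-tert-butyl 5,6-dibromo-2,3,3a,7a-tetrahydro-1H-indole-1-carboxylate, via bridged sulfone adduct 5 (not isolated)
Conditions: 4 (3 equiv), NaHCO3 (solid), toluene, 70 °C, N2
Reagents that add atoms: none
Why: The reaction is an inverse-electron-demand Diels–Alder cycloaddition in which the LUMO of diene 3, lowered by the sulfonyl group and the two bromines, meets the HOMO of the enecarbamate C=C of 4; bonding is expected to be concerted but asynchronous, with the nucleophilic β-carbon of 4 (the future C3a) leading. The closest known reaction type is the cycloaddition of halogenated thiophene 1,1-dioxides to electron-rich or strained alkenes, in which the 7-thiabicyclo[2.2.1]heptene 7,7-dioxide adduct loses SO2 at or below the reaction temperature. The six-membered carbocycle is closed by the (4+2) cycloaddition itself, both σ bonds (C3a–C4 and C7–C7a) forming suprafacially on diene and alkene, while the five-membered ring is carried in unchanged from 4. Adduct 5 then undergoes a thermally allowed cheletropic extrusion of SO2, which turns the bridgeheads C4 and C7 into sp2 carbons and leaves a 1,3-diene with C5–Br and C6–Br on its inner carbons. The two new stereocentres C3a and C7a are controlled by the cis geometry of the ring alkene of 4: both bonds form on one face, so the ring fusion must be cis, the product is racemic because no chiral element is present, and the endo/exo ratio of 5 is irrelevant because both isomers give the same 6. Regioselectivity is not an issue because 3 has a mirror plane through sulfur. The selectivity that matters is cross-cycloaddition over self-dimerisation of 3, which should be secured by the excess of 4, the matched electron demand and the β-bromines that make the C=C bonds of 3 poor 2π partners. Solid NaHCO3 takes up adventitious acid so that neither 4 nor the allylic C7a–N bond of 6 is ionised.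

Step 3
Reactants: 6 rac-cis-tert-butyl 5,6-dibromo-2,3,3a,7a-tetrahydro-1H-indole-1-carboxylate
Product: 7 tert-butyl 5,6-dibromoindoline-1-carboxylate
Conditions: DDQ (1.1 equiv), NaHCO3 (solid), toluene, 0 °C to rt
Reagents that add atoms: none
Why: Dehydrogenative aromatisation of a cyclohexa-1,3-diene by a high-potential quinone (hydride abstraction from C3a or C7a to a cyclohexadienyl cation, then proton loss); the gain of benzene aromaticity should make it fast at low temperature, and both stereocentres disappear. The C2–C3 bond of the N-acyl indoline formed is not expected to be oxidised under these conditions.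

Step 4
Reactants: 7 tert-butyl 5,6-dibromoindoline-1-carboxylate
Product: 8 5,6-dibromoindoline
Conditions: TFA, CH2Cl2, 0 °C to rt; aq. NaHCO3
Reagents that add atoms: none
Why: Acidolysis of a tert-butyl carbamate (loss of the tert-butyl cation, then decarboxylation); the aryl bromides are inert to acid, and with the ring now aromatic no C–N ionisation can occur.

Step 5
Reactants: 8 5,6-dibromoindoline
Product: 9 5,6-dibromo-1H-indole
Conditions: DDQ (1.05 equiv), 1,4-dioxane, rt
Reagents that add atoms: none
Why: Quinone dehydrogenation of an indoline to an indole; the free nitrogen lone pair assists hydride loss from C2, which is why this oxidation follows removal of the carbamate.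

Step 6
Reactants: 9 5,6-dibromo-1H-indole
Product: 11 5,6-dibromo-1-methyl-1H-indole, via sodium 5,6-dibromoindol-1-ide 10 (not isolated)
Conditions: NaH, DMF, 0 °C; MeI, 0 °C to rt
Reagents that add atoms: iodomethane, CI
Why: N-alkylation of an indolide anion (SN2); the sodium salt in a dipolar aprotic solvent should react at nitrogen and not at C3.

Step 7
Reactants: 11 5,6-dibromo-1-methyl-1H-indole
Product: 13 5,6-dibromo-1-methyl-1H-indole-3-carbaldehyde, via C3-iminium chloride 12 (not isolated)
Conditions: POCl3, DMF, 0 to 40 °C; then aq. NaOH, 60 °C
Reagents that add atoms: N,N-dimethylformamide, CN(C)C=O; water, O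
Why: Vilsmeier–Haack formylation; the chloroiminium ion attacks C3, the most nucleophilic carbon of an N-alkylindole even with two bromines on the benzene ring, and aqueous base hydrolyses iminium salt 12 to the aldehyde.

Step 8
Reactants: 13 5,6-dibromo-1-methyl-1H-indole-3-carbaldehyde
Product: 15 2,5,6-tribromo-1-methyl-1H-indole-3-carbaldehyde, via bis(indol-2-yl)zinc 14 (not isolated)
Conditions: Zn(TMP)2·2MgCl2·2LiCl (0.6 equiv; TMP = 2,2,6,6-tetramethylpiperidin-1-yl), THF, 25 °C; then Br2, −40 to 0 °C
Reagents that add atoms: bromine, BrBr
Why: Directed deprotonative zincation followed by bromodezincation; C2–H, flanked by N1 and the formyl-bearing C3, is the most acidic C–H of 13, and hindered zinc amides of this type metalate heteroaryl aldehydes without adding to the carbonyl and without halogen–metal exchange at aryl bromides. The C2–Zn bond of 14 is then cleaved by Br2 at the same carbon; an electrophilic bromination is avoided because C2 is the electron-poor β-carbon of a vinylogous formamide.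

## Compound list

1 | 3,4-dibromothiophene | Brc1cscc1Br | starting material
2 | 3,4-dibromothiophene 1-oxide (not isolated) | O=S1C=C(Br)C(Br)=C1 | intermediate
3 | 3,4-dibromothiophene 1,1-dioxide | O=S1(=O)C=C(Br)C(Br)=C1 | intermediate
4 | tert-butyl 2,3-dihydro-1H-pyrrole-1-carboxylate | CC(C)(C)OC(=O)N1CCC=C1 | starting material
5 | tert-butyl 5,6-dibromo-2,3,3a,4,7,7a-hexahydro-1H-4,7-epithioindole-1-carboxylate 8,8-dioxide (racemic, endo/exo mixture, ring-fusion hydrogens cis; not isolated) | CC(C)(C)OC(=O)N1CC[C@H]2[C@@H]1C1C(Br)=C(Br)C2S1(=O)=O | intermediate
6 | rac-(3aR,7aR)-tert-butyl 5,6-dibromo-2,3,3a,7a-tetrahydro-1H-indole-1-carboxylate (cis ring fusion) | CC(C)(C)OC(=O)N1CC[C@@H]2C=C(Br)C(Br)=C[C@H]12 | intermediate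
7 | tert-butyl 5,6-dibromoindoline-1-carboxylate | CC(C)(C)OC(=O)N1CCc2cc(Br)c(Br)cc21 | intermediate
8 | 5,6-dibromoindoline | Brc1cc2CCNc2cc1Br | intermediate
9 | 5,6-dibromo-1H-indole | Brc1cc2cc[nH]c2cc1Br | intermediate
10 | sodium 5,6-dibromoindol-1-ide (not isolated) | [Na+].Brc1cc2cc[n-]c2cc1Br | intermediate
11 | 5,6-dibromo-1-methyl-1H-indole | Cn1ccc2cc(Br)c(Br)cc21 | intermediate
12 | N-[(5,6-dibromo-1-methyl-1H-indol-3-yl)methylidene]-N-methylmethanaminium chloride (not isolated) | C[N+](C)=Cc1cn(C)c2cc(Br)c(Br)cc12.[Cl-] | intermediate
13 | 5,6-dibromo-1-methyl-1H-indole-3-carbaldehyde | Cn1cc(C=O)c2cc(Br)c(Br)cc21 | intermediate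
14 | bis(5,6-dibromo-3-formyl-1-methyl-1H-indol-2-yl)zinc (not isolated) | Cn1c([Zn]c2n(C)c3cc(Br)c(Br)cc3c2C=O)c(C=O)c2cc(Br)c(Br)cc21 | intermediate
15 | 2,5,6-tribromo-1-methyl-1H-indole-3-carbaldehyde | Cn1c(Br)c(C=O)c2cc(Br)c(Br)cc21 | target

## Step count and least certain steps

Total step count: 8 steps.
Longest linear sequence: 8 steps (1 to 15); 4 is purchased and enters at step 2.

**Step 2 (key step).**
- What may go wrong: diene 3 may be lost by self-dimerisation, or by decomposition between step 1 and step 2, faster than the moderately nucleophilic enecarbamate captures it. If acid is present, the allylic C7a–N bond of the product may ionise, which aromatises the six-membered ring and opens the five-membered ring.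
- Fallback (sets out from 1 and 4, returns at 8): exchange the diene for a silyl-blocked dioxide that can be stored. Double α-deprotonation of 1 with LiN(iPr)2 in the presence of Me3SiCl would give 3,4-dibromo-2,5-bis(trimethylsilyl)thiophene F1. mCPBA would oxidise it to 3,4-dibromo-2,5-bis(trimethylsilyl)thiophene 1,1-dioxide F2; the silyl groups make the sulfur more electron-rich for the oxidation and block dimerisation. Heating F2 with 4 in xylene should give, through the 4,7-disilylated bridged sulfone adduct F3, the cis-fused 4,7-bis(trimethylsilyl) tetrahydroindole carbamate F4. DDQ would aromatise this to tert-butyl 5,6-dibromo-4,7-bis(trimethylsilyl)indoline-1-carboxylate F5. Warm TFA would then cleave both aryl–silicon bonds by ipso-protonation together with the carbamate, which returns the route to 8.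
- Cost: a more hindered and therefore slower cycloaddition, and one extra step. This fallback also replaces step 1.

**Step 3.**
- What may go wrong: instead of dehydrogenation, the allylic C7a–N bond may ionise under acid or heat and the C3a proton be lost, giving ring-opening aromatisation. The reduced quinone formed during the reaction is acidic enough to start this.
- Fallback (sets out from 4 and 3, returns at 7): turn the aromatisation into an elimination that cannot break the C–N bond. Addition of Br2 to 4 would give rac-trans-tert-butyl 2,3-dibromopyrrolidine-1-carboxylate F6, from which Et3N removes HBr to give tert-butyl 4-bromo-2,3-dihydro-1H-pyrrole-1-carboxylate F7. Cycloaddition of F7 with 3 under the conditions of step 2, with an amine base present, should lead through the 3a-bromo bridged sulfone adduct F8 to the 3a,5,6-tribromo tetrahydroindole carbamate F9. F9 has no hydrogen on C3a, so it can aromatise only by ionisation of the tertiary, allylic C3a–Br bond and loss of the C7a proton, which gives 7 directly.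
- Cost: the bromine on the alkene makes F7 less electron-rich than 4, so the cycloaddition should be slower.

**Step 8.**
- What may go wrong: incomplete or unselective metalation (competing deprotonation at C4 or C7 next to the aryl bromines, or addition of the amide to the formyl group), and oxidation of the liberated amine by Br2 that consumes the electrophile.
- Fallback (sets out from 11, returns at 15; replaces steps 7 and 8): introduce C2–Br and the formyl group together from an oxindole. NCS would convert 11 into 5,6-dibromo-3-chloro-1-methyl-1H-indole F10. Hydrolysis with H3PO4 in 2-methoxyethanol at reflux would give 5,6-dibromo-1-methylindolin-2-one F11. POBr3 in DMF (Vilsmeier–Haack–Arnold bromoformylation) would then turn the lactam carbonyl into C2–Br and formylate C3 in the same operation, through the 2-bromo iminium bromide F12, whose aqueous hydrolysis gives 15.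

## Further compounds

F1 | step 2 | 3,4-dibromo-2,5-bis(trimethylsilyl)thiophene | C[Si](C)(C)c1sc([Si](C)(C)C)c(Br)c1Br
F2 | step 2 | 3,4-dibromo-2,5-bis(trimethylsilyl)thiophene 1,1-dioxide | C[Si](C)(C)C1=C(Br)C(Br)=C([Si](C)(C)C)S1(=O)=O
F3 | step 2 | tert-butyl 5,6-dibromo-4,7-bis(trimethylsilyl)-2,3,3a,4,7,7a-hexahydro-1H-4,7-epithioindole-1-carboxylate 8,8-dioxide (racemic, ring-fusion hydrogens cis) | CC(C)(C)OC(=O)N1CC[C@H]2[C@@H]1C1([Si](C)(C)C)C(Br)=C(Br)C2([Si](C)(C)C)S1(=O)=O
F4 | step 2 | rac-cis-tert-butyl 5,6-dibromo-4,7-bis(trimethylsilyl)-2,3,3a,7a-tetrahydro-1H-indole-1-carboxylate | CC(C)(C)OC(=O)N1CC[C@@H]2C([Si](C)(C)C)=C(Br)C(Br)=C([Si](C)(C)C)[C@H]12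
F5 | step 2 | tert-butyl 5,6-dibromo-4,7-bis(trimethylsilyl)indoline-1-carboxylate | CC(C)(C)OC(=O)N1CCc2c([Si](C)(C)C)c(Br)c(Br)c([Si](C)(C)C)c21
F6 | step 3 | rac-trans-tert-butyl 2,3-dibromopyrrolidine-1-carboxylate | CC(C)(C)OC(=O)N1CC[C@H](Br)[C@H]1Br
F7 | step 3 | tert-butyl 4-bromo-2,3-dihydro-1H-pyrrole-1-carboxylate | CC(C)(C)OC(=O)N1CCC(Br)=C1
F8 | step 3 | tert-butyl 3a,5,6-tribromo-2,3,3a,4,7,7a-hexahydro-1H-4,7-epithioindole-1-carboxylate 8,8-dioxide (racemic, Br on C3a and H on C7a cis) | CC(C)(C)OC(=O)N1CC[C@@]2(Br)[C@@H]1C1C(Br)=C(Br)C2S1(=O)=O
F9 | step 3 | rac-tert-butyl 3a,5,6-tribromo-2,3,3a,7a-tetrahydro-1H-indole-1-carboxylate (Br on C3a and H on C7a cis) | CC(C)(C)OC(=O)N1CC[C@]2(Br)C=C(Br)C(Br)=C[C@H]12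
F10 | step 8 | 5,6-dibromo-3-chloro-1-methyl-1H-indole | Cn1cc(Cl)c2cc(Br)c(Br)cc21
F11 | step 8 | 5,6-dibromo-1-methylindolin-2-one | CN1C(=O)Cc2cc(Br)c(Br)cc21
F12 | step 8 | N-[(2,5,6-tribromo-1-methyl-1H-indol-3-yl)methylidene]-N-methylmethanaminium bromide | C[N+](C)=Cc1c(Br)n(C)c2cc(Br)c(Br)cc12.[Br-]
A1 | alternative 1 | N-(but-3-yn-1-yl)-N-ethynyl-4-methylbenzenesulfonamide | Cc1ccc(cc1)S(=O)(=O)N(C#C)CCC#C
A2 | alternative 1 | bis(trimethylsilyl)acetylene | C[Si](C)(C)C#C[Si](C)(C)C
A3 | alternative 1 | cyclopentadienylcobalt dicarbonyl, CpCo(CO)2 | [Co+].[C-]#[O+].[C-]#[O+].c1cc[cH-]c1
A4 | alternative 1 | 1-tosyl-5,6-bis(trimethylsilyl)indoline | Cc1ccc(cc1)S(=O)(=O)N1CCc2cc([Si](C)(C)C)c([Si](C)(C)C)cc21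
A5 | alternative 2 | 4,5-dibromo-2-(2,2-dibromovinyl)-N-methylaniline | CNc1cc(Br)c(Br)cc1C=C(Br)Br
A6 | alternative 2 | copper monoiodide, CuI | [Cu+].[I-]
A7 | alternative 2 | 2,5,6-tribromo-1-methyl-1H-indole | Cn1c(Br)cc2cc(Br)c(Br)cc21
A8 | alternative 3 | 4,5-dibromo-2-(trimethylsilyl)phenyl trifluoromethanesulfonate | C[Si](C)(C)c1cc(Br)c(Br)cc1OS(=O)(=O)C(F)(F)F
A9 | alternative 3 | 4,5-dibromobenzyne (4,5-dibromo-1,2-didehydrobenzene) | BrC1=CC#CC=C1Br
A10 | alternative 3 | methyl 2-[(tert-butoxycarbonyl)amino]acrylate | COC(=O)C(=C)NC(=O)OC(C)(C)C
A11 | alternative 3 | rac-1-tert-butyl 2-methyl 5,6-dibromoindoline-1,2-dicarboxylate | COC(=O)C1Cc2cc(Br)c(Br)cc2N1C(=O)OC(C)(C)C
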